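## The problem

Compound 28 is a (2R,3R)-dihydroflavonol: a chroman-4-one (ring C) fused through C4a–C8a to a phloroglucinol-type ring A and bonded at C2 to a resorcinol-type ring B. Ring A carries one prenyl group at C6, between the 5- and 7-hydroxyls, and ring B a geranyl chain at C3', between the 2'- and 4'-hydroxyls. Any closure of ring C from a ring A with two equivalent free ortho oxygens also gives the 8-prenyl isomer, so the oxygen that becomes O1 must be singled out before the ring closes. The stereocentres C2 and C3 are trans. C3, the carbinol carbon next to the ketone, controls C2 once it is set, because the benzylic C2–O1 bond can open and re-close and the diequatorial trans isomer is favoured. The absolute problem is therefore to set C3 once, without an electrophilic oxidant: the three trisubstituted alkenes of the side chains would be attacked by peracids, dioxiranes or OsO4 before any enoate. The same alkenes exclude hydrogenolysis and strong acid (an ortho-hydroxy prenyl arene cyclises to a chroman), and the free polyphenolic alpha-ketol is sensitive to base and air. The enabling feature is the array around the ring fusion: O1 on C8a, the acyl carbon C4 on the adjacent C4a, and the C5 oxygen on the other side of C4a. This is the pattern left when a carboxylate adds to a 3-alkoxybenzyne at the remote carbon and the acyl group shifts to the carbanion beside the alkoxy group. The rest of ring C, O–C3–C2 in a trans relationship, maps onto a trans-3-arylglycidate.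

## Retrosynthesis

**28 ⇒ 27.** The last cut is at the four phenolic O–CH2 acetal bonds (O5, O7, O2', O4') of 27. MOM ethers were preferred to silyl ethers (lost to the fluoride of the key step), benzyl ethers (hydrogenolysis would saturate the chains) and methyl ethers (removal needs Lewis acids that cyclise prenyl phenols). They also direct every arene metalation of the route. 27 is no simpler in skeleton, but it is the form that can be assembled under basic conditions. The forward step needs acid mild enough to leave the ortho-hydroxy prenyl and geranyl arenes uncyclised.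

**27 ⇒ 12 + 23.** Three bonds are cut at once: O1–C8a, C4a–C4 and O1–C2. The neighbouring disconnection, a chalcone route (C4a–C4 by acylation or aldol, then O1–C2), leaves ring A with two equivalent ortho oxygens and hence 6- and 8-prenyl isomers. Here the aryne 24 released from 12 offers only one oxygen site, so the 6-prenyl pattern is fixed. Both stereocentres arrive in the glycidate 23: its C2 becomes C3 unchanged and its benzylic carbon becomes C2 with inversion. The precursors are two arenes of similar size, each made by routine metalation chemistry. The forward cascade (24 → aryl anion 25 → acylphenoxide 26 → 27) must deliver regioselective carboxylate addition, acyl transfer before protonation, and endo opening of the epoxide.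

**23 ⇒ 22 ⇒ 21.** The carboxylate of 23 is traced to the active amide 22, and the two oxirane C–O bonds of 22 to the E-alkene 21. Electrophilic epoxidation or dihydroxylation of a cinnamate would attack the geranyl alkenes first, and ylide-type epoxidations of aldehyde 19 give glycidic amides that cannot be hydrolysed without harming the epoxide. The N-acylpyrrole is both a reactive acceptor for a metal-bound peroxide and an acyl group that hydroxide removes at 0 °C. The forward reactions need reagent-controlled facial selectivity on an acceptor deactivated by two alkoxy groups, and isolation of a dry salt without acidification.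

**21 ⇒ 19 + 20; 19 ⇒ 17 ⇒ 14 + 15; 14 ⇒ 13.** The alkene (future C2–C3) is cut by a Wittig disconnection to aldehyde 19 and ylide 20. The formyl carbon and then the geranyl chain are removed from ring B, leading through 17 to the bis-acetal 14, geranyl bromide 15 and resorcinol 13. Both C–C bonds are made by directed ortho-metalation, which places the chain between the two oxygens and the formyl group beside one of them without isomers. Friedel–Crafts-type geranylation or formylation of the free diphenol would give mixtures and cyclised products.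

**12 ⇒ 8 ⇒ 7.** The O–S bond of the triflate and the C–Si bond are cut together (retro-Brook sequence through 9, 10 and 11), then the C–Br bond. In phenol 7 the two open ring positions are both ortho to the hydroxyl and related by the mirror plane through C1 and C4. Only one monobromide 8 can form, so the silyl group must end up between the future triflate and a MOM ether. The forward bromination must select the arene over the prenyl alkene.

**7 ⇒ 6 ⇒ 3 + 4; 3 ⇒ 2 ⇒ 1.** The prenyl C–C bond is cut back to the silyl bis-acetal 3 and prenyl bromide 4. Metalation between the two MOM ethers fixes the prenyl position, and the bulky silyl ether marks the third oxygen (the future O1) and blocks its neighbours. The alternative, direct C-prenylation of 1 and later protection, offers no way to mask only the two hydroxyls flanking the prenyl group. The price is a statistical mono-silylation of phloroglucinol 1 to give 2.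

## Roads not taken

**Alternative 1:** The cut is at C3–C4 and O1–C2. A ring-A salicylaldehyde acetal, 2-(dimethoxymethyl)-3,5-bis(methoxymethoxy)-4-(3-methylbut-2-en-1-yl)phenol A1, would be ionised by a chiral Brønsted acid to an O-methyl ortho-quinone methide. This would undergo [4+2] cycloaddition with the (E)-enol benzoate of the ring-B arylacetaldehyde A2 to give the 2,3-trans 4-methoxyflavan-3-yl benzoate A3.
- Merits: cycloadditions of ortho-quinone methides with electron-rich alkenes are well founded, the single free phenol of A1 fixes the ring-A regiochemistry, and the assembly is convergent. In the reliability of the ring-forming event itself this road is arguably better founded than the chosen one.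
- Weak points: A3 has the wrong oxidation level at C4 and an ester on O3. Hydrolysis of a highly ionisable benzylic ether, oxidation and debenzoylation of a base-sensitive alpha-ketol add three operations before deprotection. A2 needs a geometrically pure enol ester of a fragile aldehyde. The regiochemistry depends on the aryl donor overriding the acyloxy group, and asymmetric induction on an oxocarbenium with no hydrogen-bond handle is not established.
- Comparison: the chosen plan offers absolute configuration from an established catalytic epoxidation, relative configuration from a stereospecific opening, and a key-step product (27) at the correct oxidation level one step from the target.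

**Alternative 2:** The cut is at C4a–C5, so ring A is built last. Soft enolisation of the dihydropyranone keto ester A4 (methyl 4-[(2R,3R)-2-aryl-3-(methoxymethoxy)-4-oxo-3,4-dihydro-2H-pyran-6-yl]-3-oxo-2-prenylbutanoate) would let C4a attack the ester carbonyl in a Claisen (Dieckmann-type) closure, and aromatisation would give A5 with free 5- and 7-hydroxyls.
- Merits: the prenyl position and oxygen pattern are written into the chain, so ring A raises no regiochemical question, and ring A needs no protecting groups. In protecting-group economy this road is better.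
- Weak points: A4 is a sensitive tricarbonyl compound that must be built linearly with both stereocentres already in place. The nucleophile needed is the vinylogous alpha carbon, while the most acidic protons lie elsewhere in the chain. Enolisation toward C3 would epimerise it and open the ring by loss of O1.
- Comparison: the chosen plan offers convergence, a shorter longest linear sequence, and stereocentres that never meet enolising conditions.

**Alternative 3:** The cut is at C3–C4. A chiral lithium phosphite, (R*O)2POLi, would add to the aroylsilane of the racemic alpha-aryloxy aldehyde A6. Brook rearrangement, addition to the tethered aldehyde and silyl transfer would give the 3-O-triethylsilyl tetra-MOM ether A7, with C2 resolved dynamically.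
- Merits: one catalytic step would make the last C–C bond and both stereocentres. O1–C2 is formed beforehand, so ring A is unambiguous. The 3-hydroxyl emerges protected, a real advantage in handling the alpha-ketol.
- Weak points: A6 requires a doubly ortho-substituted hydroxyaryl acylsilane and O-alkylation of that hindered phenol by a secondary, highly ionisable electrophile. The alpha-aryloxy aldehyde is prone to elimination. An intramolecular cross silyl benzoin with dynamic resolution and trans selectivity is unproven, and a desilylation is added.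
- Comparison: the chosen plan offers precursors (12 and 23) reached by routine arene chemistry, stereochemistry from an established epoxidation, and one deprotection fewer.

Key step: step 13

Assumption: the facial sense of the Sm(O-i-Pr)3/H8-BINOL epoxidation of 21 is taken to follow that of other beta-aryl enoyl acceptors ((S)-ligand giving the (2R,3S)-epoxide); if the first batch shows the opposite sense, the (R)-ligand is used with no other change.

Assumption: ylide 20, a known crystalline reagent, is taken as purchasable; otherwise it is made in two operations from pyrrole, bromoacetyl bromide and PPh3.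

## Route

Step 1
Reactants: 1 phloroglucinol (benzene-1,3,5-triol)
Product: 2 5-{[tri(propan-2-yl)silyl]oxy}benzene-1,3-diol
Conditions: TIPSCl (1 equiv), imidazole, DMF, 0 °C → rt (1 in threefold excess)
Reagents that add atoms: chlorotri(propan-2-yl)silane (TIPSCl), CC(C)[Si](Cl)(C(C)C)C(C)C
Why: Statistical mono-O-silylation of a symmetrical triol; with 1 in excess the chlorosilane should be consumed mainly as the mono-ether, unreacted 1 is removed by aqueous extraction, and the oxygen that will become O1 is marked from the start.

Step 2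
Reactants: 2 5-{[tri(propan-2-yl)silyl]oxy}benzene-1,3-diol
Product: 3 [3,5-bis(methoxymethoxy)phenoxy]tri(propan-2-yl)silane
Conditions: MOMCl, i-Pr2NEt, CH2Cl2, 0 °C → rt
Reagents that add atoms: chloromethyl methyl ether (MOMCl), COCCl
Why: O-Alkylation of the two remaining phenols (acetal formation under amine base); the aryl silyl ether is stable to these conditions.

Step 3
Reactants: 3 [3,5-bis(methoxymethoxy)phenoxy]tri(propan-2-yl)silane; 4 prenyl bromide (1-bromo-3-methylbut-2-ene)
Product: 6 [3,5-bis(methoxymethoxy)-4-(3-methylbut-2-en-1-yl)phenoxy]tri(propan-2-yl)silane, via aryllithium 5 (not isolated)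
Conditions: n-BuLi, THF, 0 °C; CuI (10 mol %), 4, −78 °C → rt
Reagents that add atoms: none
Why: Directed ortho-metalation at the position flanked by both MOM ethers (the bulky silyl ether neither directs nor admits the base to its own ortho positions), then CuI-catalysed allylic substitution at the primary carbon of 4 without allylic transposition.

Step 4
Reactants: 6 [3,5-bis(methoxymethoxy)-4-(3-methylbut-2-en-1-yl)phenoxy]tri(propan-2-yl)silane
Product: 7 3,5-bis(methoxymethoxy)-4-(3-methylbut-2-en-1-yl)phenol
Conditions: TBAF, AcOH, THF, 0 °C → rt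
Reagents that add atoms: none
Why: Fluoride-induced cleavage of the aryl silyl ether; acetic acid buffers the phenoxide, and the MOM ethers and the alkene are inert.

Step 5
Reactants: 7 3,5-bis(methoxymethoxy)-4-(3-methylbut-2-en-1-yl)phenol
Product: 8 2-bromo-3,5-bis(methoxymethoxy)-4-(3-methylbut-2-en-1-yl)phenol
Conditions: NBS (1.0 equiv), CH2Cl2, −78 °C
Reagents that add atoms: N-bromosuccinimide (NBS), O=C1CCC(=O)N1Br
Why: Electrophilic aromatic bromination ortho to the free phenol; the two open ring positions are equivalent by the mirror plane through C1 and C4, so only one monobromide can form, and the phloroglucinol-type ring should outpace the trisubstituted alkene at −78 °C when one equivalent is added slowly.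

Step 6
Reactants: 8 2-bromo-3,5-bis(methoxymethoxy)-4-(3-methylbut-2-en-1-yl)phenol
Product: 12 3,5-bis(methoxymethoxy)-4-(3-methylbut-2-en-1-yl)-2-(trimethylsilyl)phenyl trifluoromethanesulfonate, via aryl trimethylsilyl ether 9 (not isolated), via ortho-lithio silyl ether 10 (not isolated), via lithium 2-silylphenoxide 11 (not isolated)
Conditions: HMDS, THF, 65 °C, then evaporation; n-BuLi, THF, −100 °C; Tf2O, −100 → −78 °C
Reagents that add atoms: hexamethyldisilazane (HMDS), C[Si](C)(C)N[Si](C)(C)C; trifluoromethanesulfonic anhydride (Tf2O), O=S(=O)(OS(=O)(=O)C(F)(F)F)C(F)(F)F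
Why: O-Silylation, bromine–lithium exchange, retro-Brook 1,3 O→C silyl shift and O-triflation of the phenoxide, the standard sequence to ortho-silylaryl triflates; the exchange is faster than any deprotonation, and the acetals and alkene tolerate brief exposure to Tf2O at low temperature.

Step 7
Reactants: 13 resorcinol (benzene-1,3-diol)
Product: 14 1,3-bis(methoxymethoxy)benzene
Conditions: MOMCl, i-Pr2NEt, CH2Cl2, 0 °C → rt
Reagents that add atoms: chloromethyl methyl ether (MOMCl), COCCl
Why: Double O-alkylation of the diphenol (acetal formation); the MOM ethers serve as directing groups in steps 8 and 9.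

Step 8
Reactants: 14 1,3-bis(methoxymethoxy)benzene; 15 geranyl bromide ((2E)-1-bromo-3,7-dimethylocta-2,6-diene)
Product: 17 2-[(2E)-3,7-dimethylocta-2,6-dien-1-yl]-1,3-bis(methoxymethoxy)benzene, via aryllithium 16 (not isolated)
Conditions: n-BuLi, THF, 0 °C → rt; CuI (10 mol %), 15, −78 °C → rt
Reagents that add atoms: none
Why: Directed ortho-metalation at C2, between the two MOM ethers, then CuI-catalysed SN2 substitution of the allylic bromide, which keeps the E geometry of the chain.

Step 9
Reactants: 17 2-[(2E)-3,7-dimethylocta-2,6-dien-1-yl]-1,3-bis(methoxymethoxy)benzene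
Product: 19 3-[(2E)-3,7-dimethylocta-2,6-dien-1-yl]-2,4-bis(methoxymethoxy)benzaldehyde, via aryllithium 18 (not isolated)
Conditions: n-BuLi, TMEDA, THF, 0 °C; DMF, −78 °C → rt; H2O
Reagents that add atoms: N,N-dimethylformamide (DMF), CN(C)C=O
Why: Second directed ortho-metalation, at the only kind of position still ortho to a MOM ether (the two are equivalent), and formylation of the aryllithium with DMF.

Step 10
Reactants: 19 3-[(2E)-3,7-dimethylocta-2,6-dien-1-yl]-2,4-bis(methoxymethoxy)benzaldehyde; 20 1-(1H-pyrrol-1-yl)-2-(triphenyl-λ5-phosphanylidene)ethan-1-one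
Product: 21 (2E)-3-{3-[(2E)-3,7-dimethylocta-2,6-dien-1-yl]-2,4-bis(methoxymethoxy)phenyl}-1-(1H-pyrrol-1-yl)prop-2-en-1-one
Conditions: toluene, 100 °C
Reagents that add atoms: none
Why: Wittig olefination with a carbonyl-stabilised ylide, which gives the E-alkene; the hindered, electron-rich aldehyde needs heating, but the acetals and chain alkenes are unaffected.

Step 11
Reactants: 21 (2E)-3-{3-[(2E)-3,7-dimethylocta-2,6-dien-1-yl]-2,4-bis(methoxymethoxy)phenyl}-1-(1H-pyrrol-1-yl)prop-2-en-1-one
Product: 22 [(2R,3S)-3-{3-[(2E)-3,7-dimethylocta-2,6-dien-1-yl]-2,4-bis(methoxymethoxy)phenyl}oxiran-2-yl](1H-pyrrol-1-yl)methanone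
Conditions: Sm(O-i-Pr)3 (10 mol %), (S)-H8-BINOL (10 mol %), Ph3As=O (10 mol %), TBHP (decane), MS 4 Å, THF, rt
Reagents that add atoms: tert-butyl hydroperoxide (TBHP), CC(C)(C)OO
Why: Catalytic asymmetric nucleophilic epoxidation (Weitz–Scheffer type): the samarium-bound peroxide adds to the beta carbon and the enolate closes the oxirane, so the E geometry becomes the trans epoxide and the binaphthol ligand sets both stereocentres by reagent control; beta-aryl enoyl pyrroles are established substrates, and a nucleophilic oxidant leaves the electron-rich chain alkenes untouched.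

Step 12
Reactants: 22 [(2R,3S)-3-{3-[(2E)-3,7-dimethylocta-2,6-dien-1-yl]-2,4-bis(methoxymethoxy)phenyl}oxiran-2-yl](1H-pyrrol-1-yl)methanone
Product: 23 potassium (2R,3S)-3-{3-[(2E)-3,7-dimethylocta-2,6-dien-1-yl]-2,4-bis(methoxymethoxy)phenyl}oxirane-2-carboxylate
Conditions: KOH (1.0 equiv), THF/H2O, 0 °C; Et2O wash; freeze-drying, then P2O5 in vacuo
Reagents that add atoms: potassium hydroxide, [K+].[OH-]
Why: Hydrolysis (acyl substitution) of the N-acylpyrrole, an active-amide acyl donor, by one equivalent of hydroxide at 0 °C, where the epoxide is not opened; the salt is never acidified because free arylglycidic acids decarboxylate, and it is dried rigorously because any proton source would divert step 13.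

Step 13
Reactants: 12 3,5-bis(methoxymethoxy)-4-(3-methylbut-2-en-1-yl)-2-(trimethylsilyl)phenyl trifluoromethanesulfonate; 23 potassium (2R,3S)-3-{3-[(2E)-3,7-dimethylocta-2,6-dien-1-yl]-2,4-bis(methoxymethoxy)phenyl}oxirane-2-carboxylate
Product: 27 (2R,3R)-2-{3-[(2E)-3,7-dimethylocta-2,6-dien-1-yl]-2,4-bis(methoxymethoxy)phenyl}-3-hydroxy-5,7-bis(methoxymethoxy)-6-(3-methylbut-2-en-1-yl)-2,3-dihydro-4H-chromen-4-one, via aryne 24 (not isolated), via aryl anion 25 (not isolated), via acylphenoxide 26 (not isolated)
Conditions: CsF, 18-crown-6, THF, 25 → 50 °C (23 in 1.3-fold excess); AcOH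
Reagents that add atoms: none
Why: Proposed new method: fluoride removes the silyl group of 12 and triflate leaves to give aryne 24; the carboxylate of 23 adds at the aryne carbon remote from the neighbouring MOM ether (future C8a), and the aryl anion 25 attacks its own ester carbonyl through a four-membered transition structure (anionic Fries-type O→C acyl shift) to give the ortho-acyl phenoxide 26 with C4 on C4a. The closest known reaction type is aryne insertion into the C–O bond of carboxylic acids, which with acrylic-type acids closes chroman-4-ones by oxa-Michael addition; an epoxide as the internal electrophile has not been shown. Ring C is then closed by 6-endo-tet opening of the epoxide, the phenoxide oxygen attacking the benzylic carbon anti to the breaking C–O bond. C3 is carried over unchanged from C2 of the glycidate and its epoxide oxygen becomes the 3-hydroxyl; the new stereocentre C2 is set by inversion at the (3S) benzylic carbon, that is by substrate control from the trans epoxide, which gives the 2,3-trans (2R,3R) isomer, and a looser, cation-like opening would converge on the same diequatorial isomer because C3 is retained. Three selectivities are needed: the regiochemistry of carboxylate addition (secured by the alkoxy group beside the aryne, which stabilises the carbanion next to oxygen), acyl transfer ahead of protonation of 25 (secured by the dry potassium salt in an aprotic solvent with no acid present), and 6-endo over 5-exo opening (secured by the 2,4-dialkoxyaryl group, which makes the benzylic carbon the electrophilic end of the epoxide while the carbonyl deactivates the alpha carbon). The glycidate is used in slight excess so that no aryne is left to arylate the product alkoxide.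

Step 14
Reactants: 27 (2R,3R)-2-{3-[(2E)-3,7-dimethylocta-2,6-dien-1-yl]-2,4-bis(methoxymethoxy)phenyl}-3-hydroxy-5,7-bis(methoxymethoxy)-6-(3-methylbut-2-en-1-yl)-2,3-dihydro-4H-chromen-4-one
Product: 28 (2R,3R)-2-{3-[(2E)-3,7-dimethylocta-2,6-dien-1-yl]-2,4-dihydroxyphenyl}-3,5,7-trihydroxy-6-(3-methylbut-2-en-1-yl)-2,3-dihydro-4H-chromen-4-one
Conditions: HCl (3 M aq.), MeOH, 40 °C
Reagents that add atoms: none
Why: Acid-catalysed solvolysis (transacetalisation to methanol) of the four aryl MOM ethers; C3 is untouched by acid and C2, should it ionise through the electron-rich ring B, re-closes to the favoured trans isomer, so the configuration of 27 is kept.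

## Compound list

1 | phloroglucinol (benzene-1,3,5-triol) | Oc1cc(O)cc(O)c1 | starting material
2 | 5-{[tri(propan-2-yl)silyl]oxy}benzene-1,3-diol | CC(C)[Si](Oc1cc(O)cc(O)c1)(C(C)C)C(C)C | intermediate
3 | [3,5-bis(methoxymethoxy)phenoxy]tri(propan-2-yl)silane | COCOc1cc(OCOC)cc(O[Si](C(C)C)(C(C)C)C(C)C)c1 | intermediate
4 | prenyl bromide (1-bromo-3-methylbut-2-ene) | CC(C)=CCBr | starting material
5 | {2,6-bis(methoxymethoxy)-4-[tri(propan-2-yl)silyloxy]phenyl}lithium | [Li]c1c(OCOC)cc(O[Si](C(C)C)(C(C)C)C(C)C)cc1OCOC | intermediate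
6 | [3,5-bis(methoxymethoxy)-4-(3-methylbut-2-en-1-yl)phenoxy]tri(propan-2-yl)silane | COCOc1cc(O[Si](C(C)C)(C(C)C)C(C)C)cc(OCOC)c1CC=C(C)C | intermediate
7 | 3,5-bis(methoxymethoxy)-4-(3-methylbut-2-en-1-yl)phenol | COCOc1cc(O)cc(OCOC)c1CC=C(C)C | intermediate
8 | 2-bromo-3,5-bis(methoxymethoxy)-4-(3-methylbut-2-en-1-yl)phenol | COCOc1cc(O)c(Br)c(OCOC)c1CC=C(C)C | intermediate
9 | [2-bromo-3,5-bis(methoxymethoxy)-4-(3-methylbut-2-en-1-yl)phenoxy]trimethylsilane | COCOc1cc(O[Si](C)(C)C)c(Br)c(OCOC)c1CC=C(C)C | intermediate
10 | {2,4-bis(methoxymethoxy)-3-(3-methylbut-2-en-1-yl)-6-[(trimethylsilyl)oxy]phenyl}lithium | COCOc1cc(O[Si](C)(C)C)c([Li])c(OCOC)c1CC=C(C)C | intermediate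
11 | lithium 3,5-bis(methoxymethoxy)-4-(3-methylbut-2-en-1-yl)-2-(trimethylsilyl)phenolate | [Li+].[O-]c1cc(OCOC)c(CC=C(C)C)c(OCOC)c1[Si](C)(C)C | intermediate
12 | 3,5-bis(methoxymethoxy)-4-(3-methylbut-2-en-1-yl)-2-(trimethylsilyl)phenyl trifluoromethanesulfonate | C[Si](C)(C)c1c(OS(=O)(=O)C(F)(F)F)cc(OCOC)c(CC=C(C)C)c1OCOC | intermediate
13 | resorcinol (benzene-1,3-diol) | Oc1cccc(O)c1 | starting material
14 | 1,3-bis(methoxymethoxy)benzene | COCOc1cccc(OCOC)c1 | intermediate
15 | geranyl bromide ((2E)-1-bromo-3,7-dimethylocta-2,6-diene) | CC(C)=CCC/C(C)=C/CBr | starting material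
16 | [2,6-bis(methoxymethoxy)phenyl]lithium | [Li]c1c(OCOC)cccc1OCOC | intermediate
17 | 2-[(2E)-3,7-dimethylocta-2,6-dien-1-yl]-1,3-bis(methoxymethoxy)benzene | COCOc1cccc(OCOC)c1C/C=C(\C)CCC=C(C)C | intermediate
18 | {3-[(2E)-3,7-dimethylocta-2,6-dien-1-yl]-2,4-bis(methoxymethoxy)phenyl}lithium | [Li]c1ccc(OCOC)c(C/C=C(\C)CCC=C(C)C)c1OCOC | intermediate
19 | 3-[(2E)-3,7-dimethylocta-2,6-dien-1-yl]-2,4-bis(methoxymethoxy)benzaldehyde | O=Cc1ccc(OCOC)c(C/C=C(\C)CCC=C(C)C)c1OCOC | intermediate
20 | 1-(1H-pyrrol-1-yl)-2-(triphenyl-λ5-phosphanylidene)ethan-1-one | O=C(C=P(c1ccccc1)(c1ccccc1)c1ccccc1)n1cccc1 | starting material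
21 | (2E)-3-{3-[(2E)-3,7-dimethylocta-2,6-dien-1-yl]-2,4-bis(methoxymethoxy)phenyl}-1-(1H-pyrrol-1-yl)prop-2-en-1-one | O=C(/C=C/c1ccc(OCOC)c(C/C=C(\C)CCC=C(C)C)c1OCOC)n1cccc1 | intermediate
22 | [(2R,3S)-3-{3-[(2E)-3,7-dimethylocta-2,6-dien-1-yl]-2,4-bis(methoxymethoxy)phenyl}oxiran-2-yl](1H-pyrrol-1-yl)methanone | O=C([C@@H]1O[C@H]1c1ccc(OCOC)c(C/C=C(\C)CCC=C(C)C)c1OCOC)n1cccc1 | intermediate
23 | potassium (2R,3S)-3-{3-[(2E)-3,7-dimethylocta-2,6-dien-1-yl]-2,4-bis(methoxymethoxy)phenyl}oxirane-2-carboxylate | [K+].[O-]C(=O)[C@@H]1O[C@H]1c1ccc(OCOC)c(C/C=C(\C)CCC=C(C)C)c1OCOC | intermediate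
24 | 3,5-bis(methoxymethoxy)-4-(3-methylbut-2-en-1-yl)benzyne (1,2-didehydrobenzene) | COCOC1=CC#CC(OCOC)=C1CC=C(C)C | intermediate
25 | potassium 2-{[(2R,3S)-3-arylglycidoyl]oxy}-4,6-bis(methoxymethoxy)-5-(3-methylbut-2-en-1-yl)benzen-1-ide (aryl = 3-geranyl-2,4-bis(methoxymethoxy)phenyl) | [K+].O=C(Oc1cc(OCOC)c(CC=C(C)C)c(OCOC)[c-]1)[C@@H]1O[C@H]1c1ccc(OCOC)c(C/C=C(\C)CCC=C(C)C)c1OCOC | intermediate
26 | potassium 2-[(2R,3S)-3-{3-[(2E)-3,7-dimethylocta-2,6-dien-1-yl]-2,4-bis(methoxymethoxy)phenyl}oxirane-2-carbonyl]-3,5-bis(methoxymethoxy)-4-(3-methylbut-2-en-1-yl)phenolate | [K+].[O-]c1cc(OCOC)c(CC=C(C)C)c(OCOC)c1C(=O)[C@@H]1O[C@H]1c1ccc(OCOC)c(C/C=C(\C)CCC=C(C)C)c1OCOC | intermediate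
27 | (2R,3R)-2-{3-[(2E)-3,7-dimethylocta-2,6-dien-1-yl]-2,4-bis(methoxymethoxy)phenyl}-3-hydroxy-5,7-bis(methoxymethoxy)-6-(3-methylbut-2-en-1-yl)-2,3-dihydro-4H-chromen-4-one | CC(C)=CCC/C(C)=C/Cc1c(OCOC)ccc([C@H]2Oc3cc(OCOC)c(CC=C(C)C)c(OCOC)c3C(=O)[C@@H]2O)c1OCOC | intermediate
28 | (2R,3R)-2-{3-[(2E)-3,7-dimethylocta-2,6-dien-1-yl]-2,4-dihydroxyphenyl}-3,5,7-trihydroxy-6-(3-methylbut-2-en-1-yl)-2,3-dihydro-4H-chromen-4-one | CC(C)=CCC/C(C)=C/Cc1c(O)ccc([C@H]2Oc3cc(O)c(CC=C(C)C)c(O)c3C(=O)[C@@H]2O)c1O | target

## Step count and least certain steps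

Total: 14 steps. Longest linear sequence: 8 steps (1 → 12 → 27 → 28, or equally 13 → 23 → 27 → 28).

**Step 13 (key step, new method).** Three things are most likely to go wrong:
- protonation of aryl anion 25 before the acyl shift, by traces of water or pyrrole in the salt, which stops the cascade at simple O-arylation;
- exo-mode opening of the epoxide at the carbon next to the carbonyl (five-membered closure), which is favoured when the doubly ortho-substituted aryl ketone twists out of conjugation;
- arylation of the product alkoxide by a second aryne, or base-induced epimerisation and ring contraction of the alpha-ketol on prolonged heating.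

Fallback, by known chemistry, from bromophenol 8 and epoxy acylpyrrole 22, returning at 27. Phenol 8 is masked with 2-methoxypropene (PPTS cat., CH2Cl2, 0 °C) as 2-bromo-1-[(2-methoxypropan-2-yl)oxy]-3,5-bis(methoxymethoxy)-4-(3-methylbut-2-en-1-yl)benzene F1. Bromine–lithium exchange (n-BuLi, THF, −78 °C) gives {6-[(2-methoxypropan-2-yl)oxy]-2,4-bis(methoxymethoxy)-3-(3-methylbut-2-en-1-yl)phenyl}lithium F2. F2 is acylated by 22 (ketone synthesis from an N-acylpyrrole, whose pyrrolyl carbinolate collapses on work-up) to the protected epoxy ketone [(2R,3S)-3-aryloxiran-2-yl]{6-[(2-methoxypropan-2-yl)oxy]-2,4-bis(methoxymethoxy)-3-(3-methylbut-2-en-1-yl)phenyl}methanone F3. PPTS in moist CH2Cl2 removes the ketal to the 2'-hydroxychalcone epoxide [(2R,3S)-3-aryloxiran-2-yl][6-hydroxy-2,4-bis(methoxymethoxy)-3-(3-methylbut-2-en-1-yl)phenyl]methanone F4. Under the same mild acid F4 closes at the benzylic carbon, the classical acid-mediated cyclisation of 2'-hydroxychalcone epoxides to trans-dihydroflavonols, giving 27.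

**Step 14.** The likely failures are acid-catalysed addition of a freed phenol to the neighbouring prenyl or geranyl double bond (chroman formation), and partial loss of the trans configuration by ionisation at C2. Fallback from 27, returning at 28: silyl-transfer deprotection under buffered, non-protic conditions in place of protic solvolysis. TMSOTf and 2,2'-bipyridyl in CH2Cl2 at 0 °C convert the aryl MOM ethers (and the 3-hydroxyl) into silyl ethers, giving the pentakis(trimethylsilyl) ether of 28, F5. Water at neutral pH then hydrolyses F5 to 28.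

**Step 11.** The likely failures are slow conjugate addition of the metal peroxide to an acceptor deactivated by ortho- and para-alkoxy groups, incomplete facial control, and acid-induced opening of the very electron-rich benzylic epoxide during chromatography (Et3N-deactivated silica is planned). Fallback from aldehyde 19, returning at 23: a carbonyl-addition route with resolution. Darzens condensation of 19 with methyl chloroacetate (NaOMe, MeOH/THF, −10 °C → rt) gives racemic methyl trans-3-{3-[(2E)-3,7-dimethylocta-2,6-dien-1-yl]-2,4-bis(methoxymethoxy)phenyl}oxirane-2-carboxylate F6. Lipase-mediated enantioselective hydrolysis, as practised on trans-3-arylglycidates, leaves the (2R,3S)-methyl ester F7 and removes the antipode as the water-soluble (2S,3R)-acid F8. KOSiMe3 in THF converts F7 into the anhydrous salt 23.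

**Step 5.** The likely failures are competing attack of the brominating agent on the prenyl double bond and a second bromination. Fallback from phenol 7, returning at 12 and bypassing steps 5 and 6: directed ortho-metalation of a carbamate, with no electrophilic halogen. Phenol 7 and isopropyl isocyanate (Et3N, CH2Cl2) give 3,5-bis(methoxymethoxy)-4-(3-methylbut-2-en-1-yl)phenyl propan-2-ylcarbamate F9. In-situ N-silylation (TBSOTf, TMEDA), ortho-lithiation (n-BuLi, TMEDA, −78 °C) and quench with TMSCl give 3,5-bis(methoxymethoxy)-4-(3-methylbut-2-en-1-yl)-2-(trimethylsilyl)phenyl propan-2-ylcarbamate F10. Carbamate cleavage (DBU, Et2NH, MeCN, 40 °C) followed by PhNTf2 in the same flask converts F10 into 12.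

## Further compounds

F1 | step 13 | 2-bromo-1-[(2-methoxypropan-2-yl)oxy]-3,5-bis(methoxymethoxy)-4-(3-methylbut-2-en-1-yl)benzene | COC(C)(C)Oc1cc(OCOC)c(CC=C(C)C)c(OCOC)c1Br
F2 | step 13 | {6-[(2-methoxypropan-2-yl)oxy]-2,4-bis(methoxymethoxy)-3-(3-methylbut-2-en-1-yl)phenyl}lithium | COC(C)(C)Oc1cc(OCOC)c(CC=C(C)C)c(OCOC)c1[Li]
F3 | step 13 | [(2R,3S)-3-{3-[(2E)-3,7-dimethylocta-2,6-dien-1-yl]-2,4-bis(methoxymethoxy)phenyl}oxiran-2-yl]{6-[(2-methoxypropan-2-yl)oxy]-2,4-bis(methoxymethoxy)-3-(3-methylbut-2-en-1-yl)phenyl}methanone | COC(C)(C)Oc1cc(OCOC)c(CC=C(C)C)c(OCOC)c1C(=O)[C@@H]1O[C@H]1c1ccc(OCOC)c(C/C=C(\C)CCC=C(C)C)c1OCOC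
F4 | step 13 | [(2R,3S)-3-{3-[(2E)-3,7-dimethylocta-2,6-dien-1-yl]-2,4-bis(methoxymethoxy)phenyl}oxiran-2-yl][6-hydroxy-2,4-bis(methoxymethoxy)-3-(3-methylbut-2-en-1-yl)phenyl]methanone | Oc1cc(OCOC)c(CC=C(C)C)c(OCOC)c1C(=O)[C@@H]1O[C@H]1c1ccc(OCOC)c(C/C=C(\C)CCC=C(C)C)c1OCOC
F5 | step 14 | (2R,3R)-2-{3-[(2E)-3,7-dimethylocta-2,6-dien-1-yl]-2,4-bis[(trimethylsilyl)oxy]phenyl}-6-(3-methylbut-2-en-1-yl)-3,5,7-tris[(trimethylsilyl)oxy]-2,3-dihydro-4H-chromen-4-one | CC(C)=CCC/C(C)=C/Cc1c(O[Si](C)(C)C)ccc([C@H]2Oc3cc(O[Si](C)(C)C)c(CC=C(C)C)c(O[Si](C)(C)C)c3C(=O)[C@@H]2O[Si](C)(C)C)c1O[Si](C)(C)C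
F6 | step 11 | racemic methyl trans-3-{3-[(2E)-3,7-dimethylocta-2,6-dien-1-yl]-2,4-bis(methoxymethoxy)phenyl}oxirane-2-carboxylate (one enantiomer drawn) | COC(=O)[C@@H]1O[C@H]1c1ccc(OCOC)c(C/C=C(\C)CCC=C(C)C)c1OCOC
F7 | step 11 | methyl (2R,3S)-3-{3-[(2E)-3,7-dimethylocta-2,6-dien-1-yl]-2,4-bis(methoxymethoxy)phenyl}oxirane-2-carboxylate | COC(=O)[C@@H]1O[C@H]1c1ccc(OCOC)c(C/C=C(\C)CCC=C(C)C)c1OCOC
F8 | step 11 | (2S,3R)-3-{3-[(2E)-3,7-dimethylocta-2,6-dien-1-yl]-2,4-bis(methoxymethoxy)phenyl}oxirane-2-carboxylic acid | OC(=O)[C@H]1O[C@@H]1c1ccc(OCOC)c(C/C=C(\C)CCC=C(C)C)c1OCOC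
F9 | step 5 | 3,5-bis(methoxymethoxy)-4-(3-methylbut-2-en-1-yl)phenyl propan-2-ylcarbamate | CC(C)NC(=O)Oc1cc(OCOC)c(CC=C(C)C)c(OCOC)c1
F10 | step 5 | 3,5-bis(methoxymethoxy)-4-(3-methylbut-2-en-1-yl)-2-(trimethylsilyl)phenyl propan-2-ylcarbamate | CC(C)NC(=O)Oc1cc(OCOC)c(CC=C(C)C)c(OCOC)c1[Si](C)(C)C
A1 | alternative 1 | 2-(dimethoxymethyl)-3,5-bis(methoxymethoxy)-4-(3-methylbut-2-en-1-yl)phenol | COC(OC)c1c(O)cc(OCOC)c(CC=C(C)C)c1OCOC
A2 | alternative 1 | (E)-2-{3-[(2E)-3,7-dimethylocta-2,6-dien-1-yl]-2,4-bis(methoxymethoxy)phenyl}ethenyl benzoate | O=C(O/C=C/c1ccc(OCOC)c(C/C=C(\C)CCC=C(C)C)c1OCOC)c1ccccc1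
A3 | alternative 1 | 2,3-trans-4-methoxyflavan-3-yl benzoate with 5,7,2',4'-MOM ethers, 6-prenyl and 3'-geranyl groups (C4 epimers) | CC(C)=CCC/C(C)=C/Cc1c(OCOC)ccc([C@H]2Oc3cc(OCOC)c(CC=C(C)C)c(OCOC)c3C(OC)[C@@H]2OC(=O)c2ccccc2)c1OCOC
A4 | alternative 2 | methyl 4-[(2R,3R)-2-{3-[(2E)-3,7-dimethylocta-2,6-dien-1-yl]-2,4-bis(methoxymethoxy)phenyl}-3-(methoxymethoxy)-4-oxo-3,4-dihydro-2H-pyran-6-yl]-2-(3-methylbut-2-en-1-yl)-3-oxobutanoate | CC(C)=CCC/C(C)=C/Cc1c(OCOC)ccc([C@H]2OC(CC(=O)C(CC=C(C)C)C(=O)OC)=CC(=O)[C@@H]2OCOC)c1OCOC
A5 | alternative 2 | (2R,3R)-dihydroflavonol with free 5,7-hydroxyls and 3,2',4'-MOM ethers | CC(C)=CCC/C(C)=C/Cc1c(OCOC)ccc([C@H]2Oc3cc(O)c(CC=C(C)C)c(O)c3C(=O)[C@@H]2OCOC)c1OCOC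
A6 | alternative 3 | racemic 2-{3-[(2E)-3,7-dimethylocta-2,6-dien-1-yl]-2,4-bis(methoxymethoxy)phenyl}-2-[3,5-bis(methoxymethoxy)-4-(3-methylbut-2-en-1-yl)-2-(triethylsilylcarbonyl)phenoxy]acetaldehyde | CC[Si](CC)(CC)C(=O)c1c(OC(C=O)c2ccc(OCOC)c(C/C=C(\C)CCC=C(C)C)c2OCOC)cc(OCOC)c(CC=C(C)C)c1OCOC
A7 | alternative 3 | 3-O-triethylsilyl ether of 27 | CC(C)=CCC/C(C)=C/Cc1c(OCOC)ccc([C@H]2Oc3cc(OCOC)c(CC=C(C)C)c(OCOC)c3C(=O)[C@@H]2O[Si](CC)(CC)CC)c1OCOC
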